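**Mulberrofuran V by Danheiser benzannulation: proposed route**

## Analysis of the target

Mulberrofuran V (23) is a 2-arylbenzofuran: benzo ring A (OH at C6) is fused to furan ring C, and C2 of the furan carries the resorcinol ring B through the C2–C1' bond. Ring B bears prenyl groups at C2' and C6', hydroxyls at C3' and C5' and its only hydrogen at C4', so the biaryl bond is flanked by two ortho prenyl groups. There is no stereocentre and no stereogenic double bond, so nothing has to be set or related. The sensitive groups are the two trisubstituted prenyl alkenes, each ortho to a free phenol (acid closes them to 2,2-dimethylchromans; halogens, hydrogenation and oxidants attack them), and the electron-rich triphenol. The difficulty is regiochemical and steric: electrophilic prenylation of a 5-arylresorcinol goes to C4' between the oxygens and not to the crowded C2' and C6', and the oxygens must be unmasked without acid. The strategy rests on two triads of ring B. C3'(O)–C4'(H)–C5'(O) is what a ketene carbonyl carbon and a terminal alkoxyacetylene deliver, and C6'(prenyl)–C1'(aryl)–C2'(prenyl) maps onto C2–C3–C4 of a cyclobutenone. Because the two flanking groups are the same, that cyclobutenone has no regiochemical ambiguity.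

## Retrosynthetic reasoning

**23 ⇒ 22 (O–CH3 at C5').** The benzannulation necessarily gives one free hydroxyl (C3') and one ether (C5'), so one O-alkyl bond must be cut at the end. Thiolate dealkylation is not suitable here: under basic conditions ring B already carries the C3' phenoxide, the second aryloxide is then a poor leaving group, and an ethyl group slows the SN2 step further. For that reason the ether is chosen as methyl, not the ethyl ether that ethoxyacetylene 3 would give, and is cleaved by a methyl Grignard melt, a non-protic method that tolerates acid-sensitive alkenes next to phenols.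

**22 ⇒ 21 (Si–O at C6).** The benzofuran phenol is carried as a triisopropylsilyl ether. It survives organolithium, dilute acid and heat, and fluoride removes it without touching the prenyl groups. Removing it before the demethylation leaves a single defined task for the last step.

**21 ⇒ 13 + 16 (C3'–C4' and C5'–C6'; C2'–C3' broken and re-formed).** Ring B is cut back to cyclobutenone 13 and methoxyacetylene 16. The carbonyl carbon of 13 becomes C3', its C2, C3 and C4 become C6', C1' and C2', and the alkyne supplies C4' (H) and C5' (OMe). The cut is made here because it sets all six substituents of ring B in one operation at the aromatic oxidation level, with no blocking group and no oxidant. The forward reaction must trap a fully substituted vinylketene regioselectively with the alkyne. Compound 16 is preferred to 3 for two reasons: the methyl ether can be cleaved at the end, and 16 cannot fragment to ketene and ethylene when heated.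

**13 ⇒ 2 + 10 (benzofuran C2–C1').** The aryl–cyclobutenone bond is made by adding C2-lithiated 2 to the carbonyl group of vinylogous ester 10, followed by acid-induced 1,3-carbonyl transposition. Benzofuran C2–H is the most acidic position of 2, so no halogen or cross-coupling is needed. The alternative, a (2+2) cycloaddition of a keteniminium salt with a 2-alkynylbenzofuran, needs more steps and exposes three nucleophilic π systems to a strong electrophile; it is kept as a fallback.

**10 ⇒ 8 + 6 (two ring bonds of the cyclobutenone).** The four-membered ring is cut into prenylketene (from acid chloride 8) and ynol ether 6. The polarity of the ketene–ynol ether (2+2) cycloaddition places the prenyl groups at C2 and C4 and the ethoxy group at C3. Since both side chains are prenyl, tautomerisation of 10 or 13 across the ring only gives the enantiomer.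

**Simple precursors.** Ynol ether 6 comes from C-alkylation of lithiated 3 with prenyl bromide 4, acid chloride 8 from acid 7, silyl ether 2 from benzofuran-6-ol 1, and 16 from chloroacetal 14 by double elimination. Compound 3 is therefore used where its ethoxy group is lost again (as ethanol in step 5).

## Alternatives that were turned down

**Alternative 1: double aromatic Claisen rearrangement.**
- Disconnection: both aryl–CH2 bonds of the prenyl groups (C2'–C1'' and C6'–C1'').
- Forward key step: heating the bis(1,1-dimethylallyl) ether A2 gives two [3,3] shifts from the C3' and C5' oxygens to C2' and C6', with allylic inversion to linear prenyl groups. An ester at C4' blocks the other ortho position. The product is A1.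
- For: both prenyl groups are installed with sound regiocontrol, and both ring B oxygens come out as free phenols. On that point it is stronger than the chosen route, which must cleave a methyl ether.
- Against: the two tertiary allyl ethers must be made on hindered, hydrogen-bonded phenols flanking an ester (propargylation and semi-hydrogenation). Each [3,3] shift must deliver carbon into a position next to the biaryl bond. Tertiary allyl aryl ethers also ionise and lose isoprene on heating. The new ortho-prenylphenols can cyclise. Afterwards the blocking ester of A1 has to be hydrolysed and decarboxylated, and an acetal protecting group removed with acid beside two prenyl groups.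
- Comparison: ring B and the benzofuran must already exist before the key step, so the route is several steps longer. The chosen route builds ring B and all its substituents in one step and needs no blocking group.

**Alternative 2: Michael–Claisen cyclohexanedione annulation, then aromatisation.**
- Disconnection: C1'–C6' and C4'–C5'.
- Forward key step: an alkoxide base adds malonate A5 to the β-carbon of enone A4 and then closes the ring by Claisen condensation of the methyl ketone onto an ester, giving dione A3.
- For: cheap commodity reagents, classical and scalable chemistry, no special alkyne and no sealed-tube step. On cost and simplicity of reagents it is stronger.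
- Against: a trisubstituted malonate anion must add to an α,β-disubstituted enone and form a quaternary carbon next to a tertiary one. That addition is reversible and sterically unfavourable. A3 is also one oxidation level below the arene: after de-ethoxycarbonylation the dione must be dehydrogenated, and the usual reagents for that (halogens, quinones, hot palladium) attack the two prenyl groups and the electron-rich benzofuran.
- Comparison: the chosen cascade reaches the aromatic oxidation level directly and creates no quaternary centre that must later be dismantled.

**Alternative 3: reductive carbonyl–ester coupling to close the furan.**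
- Disconnection: the C2=C3 bond of ring C.
- Forward key step: low-valent titanium couples the aldehyde carbon and the ester carbonyl carbon of aryl benzoate A7 and deoxygenates the adduct to benzofuran A6.
- For: the route is convergent, and the carbon that becomes C2 is attached to ring B from the start, so no organometallic addition is needed for the biaryl bond. On that point it is as strong as or stronger than step 5 of the chosen route.
- Against: it does not solve the main problem. The acid half of A7 is a 2,6-diprenyl-3,5-dioxygenated benzoic acid, and metalation or electrophilic prenylation of 3,5-dioxygenated benzoates goes to the position between the oxygens. The ester carbonyl is shielded by two ortho prenyl groups both in the acylation and in the coupling. Lewis-acidic titanium species threaten the acetal protecting groups and the prenyl groups. Three acetals must finally be removed with acid next to prenyl groups.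
- Comparison: the chosen route addresses the ring B pattern itself and ends with non-acidic deprotections.

Key step: step 7

## Route

Remark: compounds 10, 12, 13, 18 and 20 are handled as racemates or diastereomer mixtures, because every stereocentre they contain ends as an sp2 carbon of ring B.

Step 1
Reactants: 1 benzofuran-6-ol
Product: 2 6-(triisopropylsilyloxy)benzofuran
Conditions: TIPSCl, imidazole, DMF, rt
Reagents that add atoms: triisopropylsilyl chloride, CC(C)[Si](Cl)(C(C)C)C(C)C
Why: Standard O-silylation of a phenol; the bulky aryl silyl ether withstands the organolithium, dilute acid and thermal steps that follow.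

Step 2
Reactants: 3 ethoxyacetylene; 4 prenyl bromide (1-bromo-3-methylbut-2-ene)
Product: 6 1-ethoxy-5-methylhex-4-en-1-yne, via lithium ethoxyacetylide 5 (not isolated)
Conditions: n-BuLi, THF, −78 °C; then 4, DMPU, −78 °C → rt; neutral work-up, distillation under reduced pressure
Reagents that add atoms: none
Why: C-alkylation of a metalated alkoxyacetylene with a primary allylic bromide; the acetylide attacks the unhindered CH2 (SN2, not SN2'), giving the linear prenyl ynol ether.

Step 3
Reactants: 7 5-methylhex-4-enoic acid
Product: 8 5-methylhex-4-enoyl chloride
Conditions: (COCl)2, cat. DMF, CH2Cl2, 0 °C → rt; evaporate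
Reagents that add atoms: oxalyl chloride, O=C(Cl)C(=O)Cl
Why: Vilsmeier-type acid chloride formation under mild conditions; the HCl is swept out with the gaseous by-products at low temperature, so the trisubstituted alkene is not hydrochlorinated.

Step 4
Reactants: 8 5-methylhex-4-enoyl chloride; 6 1-ethoxy-5-methylhex-4-en-1-yne
Product: 10 3-ethoxy-2,4-bis(3-methylbut-2-enyl)cyclobut-2-en-1-one (racemic), via prenylketene 9 (not isolated)
Conditions: Et3N, Et2O, reflux, slow addition of 8 to 6 and the base
Reagents that add atoms: none
Why: Dehydrochlorination gives aldoketene 9, whose carbonyl carbon is attacked by the nucleophilic C2 of ynol ether 6; this ketene–alkoxyalkyne (2+2) cycloaddition is the standard entry to 3-alkoxycyclobutenones, and its polarity puts the prenyl groups at C2 and C4. Slow addition keeps the ketene concentration low so that capture competes with dimerisation; C4 is formed racemic.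

Step 5
Reactants: 2 6-(triisopropylsilyloxy)benzofuran; 10 3-ethoxy-2,4-bis(3-methylbut-2-enyl)cyclobut-2-en-1-one
Product: 13 3-[6-(triisopropylsilyloxy)benzofuran-2-yl]-2,4-bis(3-methylbut-2-enyl)cyclobut-2-en-1-one (racemic), via 2-lithiobenzofuran 11 (not isolated), via cyclobutenol adduct 12 (not isolated)
Conditions: 2, n-BuLi, THF, −78 → 0 °C; 10, −78 °C; then 1 M aq. HCl, THF, 0 °C → rt
Reagents that add atoms: water, O
Why: Benzofuran is lithiated at C2, its most acidic position, and 11 adds to the carbonyl group of vinylogous ester 10. Aqueous acid ionises the tertiary allylic alcohol 12, water adds at the ethoxy-bearing carbon and ethanol is lost, a 1,3-carbonyl transposition of the Stork–Danheiser type that is the usual way to 3-substituted cyclobutenones. The aryl silyl ether tolerates brief dilute acid and C4 stays racemic.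

Step 6
Reactants: 14 chloroacetaldehyde dimethyl acetal (2-chloro-1,1-dimethoxyethane)
Product: 16 methoxyacetylene, via sodium methoxyacetylide 15 (not isolated)
Conditions: NaNH2 (3 equiv), liq. NH3, −33 °C; NH3 evaporated; cold aq. NaCl, −20 °C → rt, distilled into a cold trap
Reagents that add atoms: none
Why: Double elimination (methanol, then HCl) with excess amide gives acetylide 15, which is protonated on aqueous quench; this is the classical preparation of simple alkoxyacetylenes. The volatile product (bp about 23 °C) is collected cold and used as a toluene solution.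

Step 7
Reactants: 13 3-[6-(triisopropylsilyloxy)benzofuran-2-yl]-2,4-bis(3-methylbut-2-enyl)cyclobut-2-en-1-one; 16 methoxyacetylene
Product: 21 5-methoxy-2,4-bis(3-methylbut-2-enyl)-3-[6-(triisopropylsilyloxy)benzofuran-2-yl]phenol, via vinylketene 17 (not isolated), via 4-vinylcyclobutenone 18 (not isolated), via dienylketene 19 (not isolated), via cyclohexadienone 20 (not isolated)
Conditions: 16 (5 equiv), toluene, sealed tube, 80 °C, then 110 °C
Reagents that add atoms: none
Why: This is a Danheiser benzannulation of a cyclobutenone with an alkoxyacetylene, the closest known reaction type, applied here to a 2,3,4-trisubstituted case. Heat opens 13 by four-electron conrotatory cleavage of the C(=O)–C4 bond to vinylketene 17, with the C4 prenyl group turning outward. The ketene carbon (future C3') bonds to the unsubstituted, nucleophilic terminus of 16 (future C4') and the ketene α-carbon (future C6') to the methoxy-bearing carbon (future C5'); the polarisation of both partners fixes this regiochemistry and places OMe meta to the new OH with H between them. Cyclobutenone 18 opens again to dienylketene 19; this opening is reversible and only the isomer with the alkenyl arm cis to the ketene goes on. Ring B closes by thermal disrotatory six-electron electrocyclisation of 19 (C3' onto C2'), and cyclohexadienone 20 tautomerises to the phenol, which makes the cascade irreversible. No stereocentre survives, since the centres of 13, 18 and 20 all become sp2 carbons of ring B. Excess 16 is needed so that capture of 17 outruns its dimerisation and its reaction with the prenyl double bonds, and the outward prenyl group of 17 lies far from the ketene carbon, which disfavours intramolecular (2+2) addition. Methoxyacetylene cannot undergo the retro-ene loss of ethylene that ethoxyacetylene 3 shows near 120 °C, so the temperature can be raised if the hindered 17 reacts slowly.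

Step 8
Reactants: 21 5-methoxy-2,4-bis(3-methylbut-2-enyl)-3-[6-(triisopropylsilyloxy)benzofuran-2-yl]phenol
Product: 22 2-[3-hydroxy-5-methoxy-2,6-bis(3-methylbut-2-enyl)phenyl]benzofuran-6-ol
Conditions: TBAF, THF, 0 °C; aq. NH4Cl
Reagents that add atoms: none
Why: Fluoride cleaves the aryl Si–O bond at 0 °C and nothing else in 21 reacts; after this step only the ArO–CH3 bond remains to be cut.

Step 9
Reactants: 22 2-[3-hydroxy-5-methoxy-2,6-bis(3-methylbut-2-enyl)phenyl]benzofuran-6-ol
Product: 23 mulberrofuran V, 5-(6-hydroxybenzofuran-2-yl)-4,6-bis(3-methylbut-2-enyl)benzene-1,3-diol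
Conditions: MeMgI (excess), Et2O, solvent removed; neat, 160 °C, reduced pressure; aq. NH4Cl
Reagents that add atoms: none
Why: Grignard-mediated ether cleavage: in the melt the magnesium-coordinated aryl methyl ether is attacked at CH3 by iodide, a Lewis-acid-assisted SN2 process that, unlike thiolate demethylation, is not stopped by the phenoxide already on ring B. The conditions are non-protic, and resorcinol methyl ethers carrying acid-sensitive alkenes ortho to oxygen are known to survive them, whereas BBr3 or HBr would close chromans. The two free phenols only consume reagent as magnesium phenoxides.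

## Compound list

1 | benzofuran-6-ol | Oc1ccc2ccoc2c1 | starting material
2 | 6-(triisopropylsilyloxy)benzofuran | CC(C)[Si](Oc1ccc2ccoc2c1)(C(C)C)C(C)C | intermediate
3 | ethoxyacetylene | C#COCC | starting material
4 | prenyl bromide (1-bromo-3-methylbut-2-ene) | CC(C)=CCBr | starting material
5 | lithium ethoxyacetylide (not isolated) | [Li]C#COCC | intermediate
6 | 1-ethoxy-5-methylhex-4-en-1-yne | CCOC#CCC=C(C)C | intermediate
7 | 5-methylhex-4-enoic acid | CC(C)=CCCC(=O)O | starting material
8 | 5-methylhex-4-enoyl chloride | CC(C)=CCCC(=O)Cl | intermediate
9 | prenylketene, 5-methylhexa-1,4-dien-1-one (not isolated) | CC(C)=CCC=C=O | intermediate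
10 | 3-ethoxy-2,4-bis(3-methylbut-2-enyl)cyclobut-2-en-1-one (racemic) | CCOC1=C(CC=C(C)C)C(=O)C1CC=C(C)C | intermediate
11 | 2-lithio-6-(triisopropylsilyloxy)benzofuran (not isolated) | [Li]c1cc2ccc(O[Si](C(C)C)(C(C)C)C(C)C)cc2o1 | intermediate
12 | 3-ethoxy-2,4-bis(3-methylbut-2-enyl)-1-[6-(triisopropylsilyloxy)benzofuran-2-yl]cyclobut-2-en-1-ol (diastereomer mixture, not isolated) | CCOC1=C(CC=C(C)C)C(O)(c2cc3ccc(O[Si](C(C)C)(C(C)C)C(C)C)cc3o2)C1CC=C(C)C | intermediate
13 | 3-[6-(triisopropylsilyloxy)benzofuran-2-yl]-2,4-bis(3-methylbut-2-enyl)cyclobut-2-en-1-one (racemic) | O=C1C(CC=C(C)C)C(c2cc3ccc(O[Si](C(C)C)(C(C)C)C(C)C)cc3o2)=C1CC=C(C)C | intermediate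
14 | chloroacetaldehyde dimethyl acetal | COC(CCl)OC | starting material
15 | sodium methoxyacetylide (not isolated) | [Na+].[C-]#COC | intermediate
16 | methoxyacetylene | C#COC | intermediate
17 | vinylketene from ring opening of 13, C4 prenyl group outward (not isolated) | O=C=C(CC=C(C)C)/C(c1cc2ccc(O[Si](C(C)C)(C(C)C)C(C)C)cc2o1)=C/CC=C(C)C | intermediate
18 | 3-methoxy-4-(3-methylbut-2-enyl)-4-alkenylcyclobut-2-en-1-one (racemic, not isolated) | O=C1C=C(OC)C1(CC=C(C)C)/C(c2cc3ccc(O[Si](C(C)C)(C(C)C)C(C)C)cc3o2)=C/CC=C(C)C | intermediate
19 | dienylketene, geometry that allows ring closure (not isolated) | O=C=C/C(OC)=C(CC=C(C)C)\C(c1cc2ccc(O[Si](C(C)C)(C(C)C)C(C)C)cc2o1)=C\CC=C(C)C | intermediate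
20 | 3-methoxy-4,6-bis(3-methylbut-2-enyl)-5-[6-(triisopropylsilyloxy)benzofuran-2-yl]cyclohexa-2,4-dien-1-one (racemic, not isolated) | O=C1C=C(OC)C(CC=C(C)C)=C(c2cc3ccc(O[Si](C(C)C)(C(C)C)C(C)C)cc3o2)C1CC=C(C)C | intermediate
21 | 5-methoxy-2,4-bis(3-methylbut-2-enyl)-3-[6-(triisopropylsilyloxy)benzofuran-2-yl]phenol | COc1cc(O)c(CC=C(C)C)c(-c2cc3ccc(O[Si](C(C)C)(C(C)C)C(C)C)cc3o2)c1CC=C(C)C | intermediate
22 | 2-[3-hydroxy-5-methoxy-2,6-bis(3-methylbut-2-enyl)phenyl]benzofuran-6-ol | COc1cc(O)c(CC=C(C)C)c(-c2cc3ccc(O)cc3o2)c1CC=C(C)C | intermediate
23 | mulberrofuran V | CC(C)=CCc1c(O)cc(O)c(CC=C(C)C)c1-c1cc2ccc(O)cc2o1 | target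

## Step count and least certain steps

Total: 9 steps. Longest linear sequence: 6 steps (3 → 6 → 10 → 13 → 21 → 22 → 23).

**Step 7 (key step).** The most likely failure is slow capture of the congested, fully substituted vinylketene by the alkyne. The ketene would then be consumed by dimerisation, by ene or (2+2) reactions with the electron-rich prenyl double bonds after E/Z equilibration, or by O-acylation of the product phenol. The fallback removes the trisubstituted alkenes from the cascade and installs the prenyl groups afterwards; it sets out from 3 and 2 and comes back at 21. Lithiated 3 is alkylated with allyl bromide to 1-ethoxypent-4-en-1-yne F1. Pent-4-enoyl chloride and Et3N with F1 give 3-ethoxy-2,4-di(prop-2-enyl)cyclobut-2-en-1-one F2. Addition of 11 and acid hydrolysis as in step 5 give 2,4-di(prop-2-enyl)-3-[6-(triisopropylsilyloxy)benzofuran-2-yl]cyclobut-2-en-1-one F3. Benzannulation of F3 with 16 gives 5-methoxy-2,4-di(prop-2-enyl)-3-[6-(triisopropylsilyloxy)benzofuran-2-yl]phenol F4. Cross-metathesis of both allyl groups with 2-methylbut-2-ene (second-generation Grubbs catalyst, CH2Cl2, 40 °C) then gives 21.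

**Step 4.** The aldoketene may dimerise faster than it is captured by the disubstituted ynol ether, which would give little cyclobutenone. The fallback builds the four-membered ring by keteniminium–alkyne (2+2) cycloaddition; it sets out from 2 and 8 and comes back at 13, bypassing steps 4 and 5. Compound 2 is lithiated at C2 and formylated with DMF to 6-(triisopropylsilyloxy)benzofuran-2-carbaldehyde F5. CBr4 and PPh3 convert F5 into 2-(2,2-dibromoethenyl)-6-(triisopropylsilyloxy)benzofuran F6. n-BuLi (2 equiv) and then 4 in THF/DMPU give 2-(5-methylhex-4-en-1-ynyl)-6-(triisopropylsilyloxy)benzofuran F7. Separately, 8 and dimethylamine give N,N,5-trimethylhex-4-enamide F8. Activation of F8 with Tf2O and 2,4,6-collidine in 1,2-dichloroethane, cycloaddition with F7 at reflux and aqueous NaHCO3 hydrolysis give 13. The aryl group ends at C3 because the cationic intermediate is best stabilised next to the benzofuran.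

**Step 5.** Proton transfer may compete with carbonyl addition, either as enolisation of 10 at C4 by the aryllithium or as incomplete or misdirected lithiation of 2. Partial desilylation in the acid step is a lesser risk. The fallback replaces the carbonyl addition by a cross-coupling; it sets out from 10 and 2 and comes back at 13. Dilute aqueous acid hydrolyses 10 to 3-hydroxy-2,4-bis(3-methylbut-2-enyl)cyclobut-2-en-1-one F9, which is a single enol by symmetry. Oxalyl chloride with catalytic DMF gives 3-chloro-2,4-bis(3-methylbut-2-enyl)cyclobut-2-en-1-one F10. Quenching 11 with Bu3SnCl gives tributyl[6-(triisopropylsilyloxy)benzofuran-2-yl]stannane F11. Stille coupling of F10 with F11 (Pd(PPh3)4, CuI, DMF, 60 °C, below the ring-opening temperature) gives 13.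

**Step 9.** Demethylation may be incomplete, or heat may drive cyclisation or migration of a prenyl group next to a magnesium phenoxide at 160 °C. The fallback avoids an alkyl ether altogether by making the alkyne oxygen substituent fluoride-labile; it sets out from 13 and comes back at 23. 2-(Trimethylsilyl)ethanol, KH and trichloroethylene give (E)-[2-(1,2-dichloroethenyloxy)ethyl]trimethylsilane F12. n-BuLi (2 equiv) and protonation give [2-(ethynyloxy)ethyl]trimethylsilane F13. Benzannulation of 13 with F13 at 80 °C gives 2,4-bis(3-methylbut-2-enyl)-3-[6-(triisopropylsilyloxy)benzofuran-2-yl]-5-[2-(trimethylsilyl)ethoxy]phenol F14. CsF in DMF at 90 °C removes both the silyl ether and the 2-(trimethylsilyl)ethyl group and gives 23.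

## Further compounds

F1 | step 7 | 1-ethoxypent-4-en-1-yne | CCOC#CCC=C
F2 | step 7 | 3-ethoxy-2,4-di(prop-2-enyl)cyclobut-2-en-1-one (racemic) | CCOC1=C(CC=C)C(=O)C1CC=C
F3 | step 7 | 2,4-di(prop-2-enyl)-3-[6-(triisopropylsilyloxy)benzofuran-2-yl]cyclobut-2-en-1-one (racemic) | O=C1C(CC=C)C(c2cc3ccc(O[Si](C(C)C)(C(C)C)C(C)C)cc3o2)=C1CC=C
F4 | step 7 | 5-methoxy-2,4-di(prop-2-enyl)-3-[6-(triisopropylsilyloxy)benzofuran-2-yl]phenol | COc1cc(O)c(CC=C)c(-c2cc3ccc(O[Si](C(C)C)(C(C)C)C(C)C)cc3o2)c1CC=C
F5 | step 4 | 6-(triisopropylsilyloxy)benzofuran-2-carbaldehyde | O=Cc1cc2ccc(O[Si](C(C)C)(C(C)C)C(C)C)cc2o1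
F6 | step 4 | 2-(2,2-dibromoethenyl)-6-(triisopropylsilyloxy)benzofuran | BrC(Br)=Cc1cc2ccc(O[Si](C(C)C)(C(C)C)C(C)C)cc2o1
F7 | step 4 | 2-(5-methylhex-4-en-1-ynyl)-6-(triisopropylsilyloxy)benzofuran | CC(C)=CCC#Cc1cc2ccc(O[Si](C(C)C)(C(C)C)C(C)C)cc2o1
F8 | step 4 | N,N,5-trimethylhex-4-enamide | CC(C)=CCCC(=O)N(C)C
F9 | step 5 | 3-hydroxy-2,4-bis(3-methylbut-2-enyl)cyclobut-2-en-1-one (racemic) | OC1=C(CC=C(C)C)C(=O)C1CC=C(C)C
F10 | step 5 | 3-chloro-2,4-bis(3-methylbut-2-enyl)cyclobut-2-en-1-one (racemic) | ClC1=C(CC=C(C)C)C(=O)C1CC=C(C)C
F11 | step 5 | tributyl[6-(triisopropylsilyloxy)benzofuran-2-yl]stannane | CCCC[Sn](CCCC)(CCCC)c1cc2ccc(O[Si](C(C)C)(C(C)C)C(C)C)cc2o1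
F12 | step 9 | (E)-[2-(1,2-dichloroethenyloxy)ethyl]trimethylsilane | C[Si](C)(C)CCO/C(Cl)=C\Cl
F13 | step 9 | [2-(ethynyloxy)ethyl]trimethylsilane | C#COCC[Si](C)(C)C
F14 | step 9 | 2,4-bis(3-methylbut-2-enyl)-3-[6-(triisopropylsilyloxy)benzofuran-2-yl]-5-[2-(trimethylsilyl)ethoxy]phenol | C[Si](C)(C)CCOc1cc(O)c(CC=C(C)C)c(-c2cc3ccc(O[Si](C(C)C)(C(C)C)C(C)C)cc3o2)c1CC=C(C)C
A1 | alternative 1 | methyl 2,6-dihydroxy-4-[6-(methoxymethoxy)benzofuran-2-yl]-3,5-bis(3-methylbut-2-enyl)benzoate | COC(=O)c1c(O)c(CC=C(C)C)c(-c2cc3ccc(OCOC)cc3o2)c(CC=C(C)C)c1O
A2 | alternative 1 | methyl 4-[6-(methoxymethoxy)benzofuran-2-yl]-2,6-bis(2-methylbut-3-en-2-yloxy)benzoate | COC(=O)c1c(OC(C)(C)C=C)cc(-c2cc3ccc(OCOC)cc3o2)cc1OC(C)(C)C=C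
A3 | alternative 2 | ethyl 6-[6-(methoxymethoxy)benzofuran-2-yl]-1,5-bis(3-methylbut-2-enyl)-2,4-dioxocyclohexane-1-carboxylate (diastereomer mixture) | CCOC(=O)C1(CC=C(C)C)C(=O)CC(=O)C(CC=C(C)C)C1c1cc2ccc(OCOC)cc2o1
A4 | alternative 2 | (E)-3-{[6-(methoxymethoxy)benzofuran-2-yl]methylidene}-6-methylhept-5-en-2-one | CC(=O)/C(CC=C(C)C)=C/c1cc2ccc(OCOC)cc2o1
A5 | alternative 2 | diethyl 2-(3-methylbut-2-enyl)propanedioate | CCOC(=O)C(CC=C(C)C)C(=O)OCC
A6 | alternative 3 | 2-[3,5-bis(methoxymethoxy)-2,6-bis(3-methylbut-2-enyl)phenyl]-6-(methoxymethoxy)benzofuran | CC(C)=CCc1c(OCOC)cc(OCOC)c(CC=C(C)C)c1-c1cc2ccc(OCOC)cc2o1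
A7 | alternative 3 | 2-formyl-5-(methoxymethoxy)phenyl 3,5-bis(methoxymethoxy)-2,6-bis(3-methylbut-2-enyl)benzoate | O=Cc1ccc(OCOC)cc1OC(=O)c1c(CC=C(C)C)c(OCOC)cc(OCOC)c1CC=C(C)C
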